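**Retrosynthetic overview**

1. Pieces, in the order used: aryl Grignard 1 and veratraldehyde 2 give, through alkoxide 3, the benzhydryl carbonate 4; tiglic aldehyde 5 supplies C2, C3, C4 and both C-methyl groups.
2. Key disconnection, C1–C2: the β-carbon of 5, made nucleophilic as a carbene-bound homoenolate, is joined to the diarylmethyl cation released from 4. This gives ester 6 and sets the C2 stereocentre, the only one set by a catalyst.
3. Last disconnection, C4–C4a: one-pot reduction of 6 (aluminium hemiacetal 7, aldehyde 8) and Friedel–Crafts cyclodehydration (tetralol 9) give target 10. The choice between the two diastereotopic aryl groups sets C1 trans to the C2 methyl.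
4. Ring order: both benzene rings are bought; ring B (the dihydronaphthalene carbocycle) is the only ring formed, in the final step.

Assumption: the (5aS,10bR) antipode of the triazolium precatalyst is taken to give the 3S ester 6; if the sense of induction proves opposite, the equally available (5aR,10bS) salt is used with no other change.

The target is (1R,2S)-configured, with the C1 aryl and C2 methyl trans.

**Route**

Step 1
Reactants: 1 3,4-dimethoxyphenylmagnesium bromide; 2 3,4-dimethoxybenzaldehyde (veratraldehyde)
Product: 4 bis(3,4-dimethoxyphenyl)methyl methyl carbonate, via magnesium alkoxide 3 (not isolated)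
Conditions: 1 (1.05 equiv, 0.5 M in THF), 2, THF, 0 °C, 1 h; then ClCO2Me (1.3 equiv), 0 °C → rt; aq. NaHCO3 work-up; crystallisation or Et3N-deactivated silica
Reagents that add atoms: methyl chloroformate, COC(=O)Cl
Why: Grignard 1,2-addition to an aldehyde followed by in situ O-acylation of the magnesium alkoxide with a chloroformate; the carbinol carbon carries two identical aryl groups, so no stereocentre arises.

Step 2
Reactants: 4 bis(3,4-dimethoxyphenyl)methyl methyl carbonate; 5 (E)-2-methylbut-2-enal (tiglic aldehyde)
Product: 6 methyl (3S)-4,4-bis(3,4-dimethoxyphenyl)-2,3-dimethylbutanoate (mixture of C2 epimers)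
Conditions: 5 (2.0 equiv), (5aS,10bR)-2-(2,4,6-trimethylphenyl)-5a,10b-dihydro-4H,6H-indeno[2,1-b][1,2,4]triazolo[4,3-d][1,4]oxazin-2-ium chloride (15 mol%), NaOAc (20 mol%), Mg(OTf)2 (20 mol%), 4 Å MS, THF, 0 °C → rt, Ar; 4 (1.0 equiv) added by syringe pump over 6 h
Reagents that add atoms: none
Why: Proposed new method: the free carbene adds to 5 and, after proton transfer, makes its β-carbon nucleophilic (homoenolate reactivity), while Mg(OTf)2 ionises 4 to the doubly alkoxy-stabilised diarylmethyl cation and methyl carbonate anion; C–C bond formation at the β-carbon on the face left open by the aminoindanol backbone sets the 3S centre, the azolium enolate is then protonated at C2 without control (that centre is erased later), and methoxide released by loss of CO2 from the leaving group takes over the acyl group to give 6 and free carbene; 5 alone is inert to the cation, so there is no racemic background; the closest known reactions are carbene-catalysed homoenolate 1,6-additions to para-quinone methides and carbene redox esterifications in which an alkoxide released in situ turns over the acyl azolium.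

Step 3
Reactants: 6 methyl (3S)-4,4-bis(3,4-dimethoxyphenyl)-2,3-dimethylbutanoate
Product: 10 (1R,2S)-1-(3,4-dimethoxyphenyl)-6,7-dimethoxy-2,3-dimethyl-1,2-dihydronaphthalene, via aluminium hemiacetal 7 (not isolated), via aldehyde 8 (not isolated), via tetralol 9 (not isolated)
Conditions: i-Bu2AlH (1.15 equiv), CH2Cl2, −78 °C, 1 h; then CF3CO2H (10 equiv), −78 → 0 °C, 2 h (0.02 M); aq. NaHCO3/KNaC4H4O6 work-up; chromatography
Reagents that add atoms: none
Why: Partial ester reduction stops at the tetrahedral aluminium hemiacetal at −78 °C, acid releases the aldehyde, and a Bradsher-type intramolecular Friedel–Crafts hydroxyalkylation para to a methoxy group followed by E1 dehydration gives the conjugated C3=C4 alkene; C1 is set by which of the two diastereotopic aryl rings attacks, the half-chair with the spectator aryl and the C2 methyl anti (pseudo-diaxial) avoiding both the peri contact with H8 and an aryl/methyl gauche contact, so the trans (1R) isomer should dominate, while C2 is untouched and both C3 epimers converge.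

**Compound list**

1 | 3,4-dimethoxyphenylmagnesium bromide | COc1ccc([Mg]Br)cc1OC | starting material
2 | 3,4-dimethoxybenzaldehyde (veratraldehyde) | COc1ccc(C=O)cc1OC | starting material
3 | bromomagnesium bis(3,4-dimethoxyphenyl)methanolate | COc1ccc(C(O[Mg]Br)c2ccc(OC)c(OC)c2)cc1OC | intermediate
4 | bis(3,4-dimethoxyphenyl)methyl methyl carbonate | COC(=O)OC(c1ccc(OC)c(OC)c1)c1ccc(OC)c(OC)c1 | intermediate
5 | (E)-2-methylbut-2-enal (tiglic aldehyde) | C/C=C(\C)C=O | starting material
6 | methyl (3S)-4,4-bis(3,4-dimethoxyphenyl)-2,3-dimethylbutanoate, C2 unspecified | COC(=O)C(C)[C@@H](C)C(c1ccc(OC)c(OC)c1)c1ccc(OC)c(OC)c1 | intermediate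
7 | [(3S)-4,4-bis(3,4-dimethoxyphenyl)-1-methoxy-2,3-dimethylbutoxy]bis(2-methylpropyl)alumane (aluminium hemiacetal), C1 and C2 unspecified | COC(O[Al](CC(C)C)CC(C)C)C(C)[C@@H](C)C(c1ccc(OC)c(OC)c1)c1ccc(OC)c(OC)c1 | intermediate
8 | (3S)-4,4-bis(3,4-dimethoxyphenyl)-2,3-dimethylbutanal, C2 unspecified | O=CC(C)[C@@H](C)C(c1ccc(OC)c(OC)c1)c1ccc(OC)c(OC)c1 | intermediate
9 | (3S,4R)-4-(3,4-dimethoxyphenyl)-6,7-dimethoxy-2,3-dimethyl-1,2,3,4-tetrahydronaphthalen-1-ol, C1 and C2 unspecified, aryl and C3 methyl trans | COc1ccc([C@@H]2c3cc(OC)c(OC)cc3C(O)C(C)[C@H]2C)cc1OC | intermediate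
10 | (1R,2S)-1-(3,4-dimethoxyphenyl)-6,7-dimethoxy-2,3-dimethyl-1,2-dihydronaphthalene (aryl and C2 methyl trans) | COc1ccc([C@@H]2c3cc(OC)c(OC)cc3C=C(C)[C@H]2C)cc1OC | target

**Totals**

Total step count: 3. Longest linear sequence: 3 (1/2 → 4 → 6 → 10).

**Steps most likely to fail, with fallbacks**

Step 2 (highest risk). The free carbene may be alkylated irreversibly by the cation, attack may occur at the acyl carbon instead of the β-carbon, the α-methyl enal may be slow to form the homoenolate, the ion pair may collapse to the benzhydryl methyl ether, and the ee is unproven. The fallback sets out from 2 and 5 and comes back at 6. The same triazolium salt with LiCl (20 mol%) and DBU (15 mol%) in THF promotes the well-behaved homoenolate addition of 5 to the neutral aldehyde 2 with lactonisation. This gives (4R)-5-(3,4-dimethoxyphenyl)-3,4-dimethyloxolan-2-one F1. Treating it with 1,2-dimethoxybenzene (5 equiv) and CF3SO3H in CH2Cl2 at 0 °C ionises the benzylic C–O bond, and the arene traps the cation para to a methoxy group. The product is (3S)-4,4-bis(3,4-dimethoxyphenyl)-2,3-dimethylbutanoic acid F2. The former benzylic centre becomes the non-stereogenic diarylmethyl carbon, so only the carbene-set C4 centre matters. Esterification (MeOH, catalytic H2SO4, reflux) returns to 6.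

Step 3. Risks are over-reduction by i-Bu2AlH, acid-induced oligomerisation of the electron-rich styrene, and a modest trans:cis ratio at C1. The fallback sets out from 6 and comes back at 8. LiAlH4 in THF at 0 °C reduces 6 fully to (3S)-4,4-bis(3,4-dimethoxyphenyl)-2,3-dimethylbutan-1-ol F3. Dess–Martin periodinane with NaHCO3 in CH2Cl2 oxidises it to aldehyde 8, which is now isolated and purified. Ring closure is then a separate operation under only catalytic acid with water removal (TsOH·H2O 5 mol%, benzene, reflux, Dean–Stark), passing through 9 to 10. The lower acid load lets the reaction be stopped before the alkene degrades and the cis isomer be removed by chromatography.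

Step 1. The electron-rich benzhydryl carbonate may ionise and lose CO2 to the methyl ether during work-up or on silica. The fallback sets out from 1 and 2 and comes back at 4. The Grignard adduct is quenched with aq. NH4Cl and bis(3,4-dimethoxyphenyl)methanol F4 is isolated as a bench-stable solid. It is acylated just before use with dimethyl dicarbonate and catalytic DMAP in THF, the volatiles are stripped, and the crude solution of 4 is fed directly into step 2.

**Further compounds**

F1 | step 2 | (4R)-5-(3,4-dimethoxyphenyl)-3,4-dimethyloxolan-2-one, C3 and C5 unspecified | O=C1OC(c2ccc(OC)c(OC)c2)[C@H](C)C1C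
F2 | step 2 | (3S)-4,4-bis(3,4-dimethoxyphenyl)-2,3-dimethylbutanoic acid, C2 unspecified | OC(=O)C(C)[C@@H](C)C(c1ccc(OC)c(OC)c1)c1ccc(OC)c(OC)c1
F3 | step 3 | (3S)-4,4-bis(3,4-dimethoxyphenyl)-2,3-dimethylbutan-1-ol, C2 unspecified | OCC(C)[C@@H](C)C(c1ccc(OC)c(OC)c1)c1ccc(OC)c(OC)c1
F4 | step 1 | bis(3,4-dimethoxyphenyl)methanol | COc1ccc(C(O)c2ccc(OC)c(OC)c2)cc1OC
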